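**Plan**

Numbering (germacrane type): ring A (furanone) = O1, C1, C2, C3(=O), C4(Me). C5 = exocyclic =CH. Ring B (butenolide) = O, C6, C7, C11, C12(=O). C8 = CH–O-acyl, C9 = CH2, C10 = CHMe, C13 = CH2OH on C11.
Cuts, in retrosynthetic order: both C(sp2)–CH2OH bonds (C11–C13 and the one in the acrylate) and the C8–O ester; then C4–C5; then C7–C8; then C5=C6 (C5 from an orthoformate) and ring A (C1–C2, C1–O1).
Enabling feature: C4 is C2 of the 3(2H)-furanone ring A, the nucleophilic α-carbon of an aromatic 3-silyloxyfuran. C5 is the exocyclic δ-carbon on ring B, the cationic carbon of an aromatic 2-silyloxyfurfuryl ion. Both five-membered rings are one silyl shift from furans, so C4–C5, the most hindered bond, is a matched donor–acceptor pair.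
Forward: ring A is made first and stored as its silyloxyfuran. Ring B is bought as 3,4-dibromofuran-2(5H)-one and given C5. The halves are joined at C7–C8, and the nine-membered ring O1–C1–C10–C9–C8–C7–C6–C5–C4 is closed last at C4–C5. That closure also creates the quaternary carbon, unveils the furanone and sets the 5E alkene.
Stereochemistry: C10 comes from commercial (S)-methylsuccinic acid 4-methyl ester, C8 from the chiral ligand of the Ni/Cr coupling, and C4 from C8 by transannular control in the ring closure.

Key step: step 8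

Remark: but-3-yn-2-ol (4) is used as the racemate, because its carbinol carbon (later C4) becomes planar in step 4. Compounds 6–8 are therefore epimer pairs at that carbon, and their SMILES leave it undefined.

**Step 1**
Reactants: 1 (S)-4-methoxy-2-methyl-4-oxobutanoic acid
Product: 3 methyl (S)-4-[methoxy(methyl)amino]-3-methyl-4-oxobutanoate, via acyl imidazole 2 (not isolated)
Conditions: CDI, CH2Cl2, 0 °C to rt; then MeNH(OMe)·HCl, rt
Reagents that add atoms: N,O-dimethylhydroxylamine hydrochloride, CNOC.Cl
Why: Weinreb amide formation through the acyl imidazole activates only the free acid (C1) and leaves the methyl ester (C8) and the C10 stereocentre untouched.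

**Step 2**
Reactants: 3 methyl (S)-4-[methoxy(methyl)amino]-3-methyl-4-oxobutanoate; 4 but-3-yn-2-ol (racemic)
Product: 6 methyl (3S)-7-hydroxy-3-methyl-4-oxooct-5-ynoate, via dilithiated butynol 5 (not isolated)
Conditions: 4, n-BuLi (2 equiv per 4), THF, −78 °C; then 3, −78 to −30 °C; aqueous work-up
Reagents that add atoms: none
Why: Weinreb ketone synthesis: the acetylide carbon of 5 adds to the chelating N-methoxy amide faster than to the methyl ester at low temperature, and the tetrahedral lithium chelate that persists until work-up blocks a second addition and enolisation at C10.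

**Step 3**
Reactants: 6 methyl (3S)-7-hydroxy-3-methyl-4-oxooct-5-ynoate
Product: 8 methyl (3S)-3-(5-methyl-4-oxo-4,5-dihydrofuran-2-yl)butanoate, via enaminone 7 (not isolated)
Conditions: Et2NH, EtOH, rt; then AcOH–H2O, rt
Reagents that add atoms: none
Why: Classical conversion of a γ-hydroxy ynone into a 3(2H)-furanone: aza-Michael addition of the amine at C3 gives 7, and in aqueous acid the C4 hydroxyl closes on the C1 carbonyl (5-exo-trig), water is lost and the vinylogous iminium is hydrolysed to the C3 ketone, C4 arising as an inconsequential epimer pair.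

**Step 4**
Reactants: 8 methyl (3S)-3-(5-methyl-4-oxo-4,5-dihydrofuran-2-yl)butanoate
Product: 9 methyl (3S)-3-[5-methyl-4-(triisopropylsilyloxy)furan-2-yl]butanoate
Conditions: TIPSOTf, Et3N, CH2Cl2, 0 °C
Reagents that add atoms: triisopropylsilyl trifluoromethanesulfonate, CC(C)[Si](C(C)C)(C(C)C)OS(=O)(=O)C(F)(F)F
Why: Silyl enol ether formation by soft enolisation: removal of the C4 proton is driven by aromatisation to the furan, so the ester and C10–H are left alone, and the bulky TIPS group both stabilises the electron-rich furan and serves as a steric control element in step 8.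

**Step 5**
Reactants: 9 methyl (3S)-3-[5-methyl-4-(triisopropylsilyloxy)furan-2-yl]butanoate
Product: 10 (3S)-3-[5-methyl-4-(triisopropylsilyloxy)furan-2-yl]butanal
Conditions: DIBAL-H (1.1 equiv), CH2Cl2, −78 °C; Rochelle salt work-up
Reagents that add atoms: none
Why: Partial ester reduction with DIBAL-H through the aluminium hemiacetal that is stable at −78 °C; ring A carries no carbonyl group at this stage, which is why step 4 comes first, and C10 is β to the new aldehyde and cannot epimerise.

**Step 6**
Reactants: 11 3,4-dibromofuran-2(5H)-one; 12 trimethyl orthoformate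
Product: 15 (5Z)-3,4-dibromo-5-(methoxymethylidene)furan-2(5H)-one, via silyloxyfuran 13 (not isolated), via dimethyl acetal 14 (not isolated)
Conditions: TBSOTf (2.5 equiv), iPr2NEt (3 equiv), CH2Cl2, 0 °C to rt
Reagents that add atoms: none
Why: One-pot silyl dienol ether formation and vinylogous Mukaiyama addition of the 2-silyloxyfuran 13 to the dimethoxycarbenium ion from 12 at the free γ-carbon C6 (the α-carbon is blocked by bromine), followed by the known silyl triflate/amine conversion of an acetal into its enol ether, here eased by the acidic C6–H; the Z isomer is expected for steric reasons and the geometry is erased in step 8.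

**Step 7**
Reactants: 10 (3S)-3-[5-methyl-4-(triisopropylsilyloxy)furan-2-yl]butanal; 15 (5Z)-3,4-dibromo-5-(methoxymethylidene)furan-2(5H)-one
Product: 16 (5Z)-3-bromo-5-(methoxymethylidene)-4-{(1S,3S)-3-[5-methyl-4-(triisopropylsilyloxy)furan-2-yl]-1-(triethylsilyloxy)butyl}furan-2(5H)-one
Conditions: CrCl2 (10 mol %), chiral oxazoline–sulfonamide ligand (11 mol %, the antipode that delivers 8S), NiCl2·(2,9-dimethylphenanthroline) (2 mol %), Mn, TESCl, LiCl, MeCN, rt
Reagents that add atoms: chlorotriethylsilane, CC[Si](Cl)(CC)CC
Why: Catalytic asymmetric Nozaki–Hiyama–Kishi coupling: nickel inserts into the C7–Br bond, the vinylogous acyl bromide that also reacts first in known cross-couplings of 3,4-dibromobutenolides, the alkenylchromium species adds only to the aldehyde with the face set by the chiral ligand (8S), and the chlorosilane that turns over the chromium leaves C8–O protected as its TES ether.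

**Step 8**
Reactants: 16 (5Z)-3-bromo-5-(methoxymethylidene)-4-{(1S,3S)-3-[5-methyl-4-(triisopropylsilyloxy)furan-2-yl]-1-(triethylsilyloxy)butyl}furan-2(5H)-one
Product: 18 (4S,5E,8S,10S)-11-bromo-3-oxo-8-(triethylsilyloxy)-13-nor-1,4-epoxygermacra-1,5,7(11)-trien-12,6-olide, via C5-methoxy macrocycle 17 (not isolated)
Conditions: TMSOTf (20 mol %), 2,6-di-tert-butyl-4-methylpyridine (30 mol %), CH2Cl2, −40 to 0 °C, 16 added by syringe pump to a final 1 mM
Reagents that add atoms: none
Why: Proposed new method: the silyl triflate silylates the lactone carbonyl oxygen of 16, which turns the 5-(methoxymethylidene)butenolide into an aromatic 2-silyloxyfurfuryl oxocarbenium ion that is electrophilic at C5, C4 of the 3-silyloxyfuran attacks it to give 17 (ring A now the furanone, ring B a 2-silyloxyfuran), and vinylogous loss of the C5 methoxy group as the methoxysilane re-forms the butenolide, creates C5=C6 and returns the silyl cation, so the process is catalytic in Lewis acid. The closest known reaction types are the Mukaiyama aldol reaction of 3-silyloxyfurans at their C2 carbon, the Lewis acid addition–elimination of silyl enol ethers on β-alkoxy enones and nucleophilic vinylic substitutions that build quaternary carbons, whereas the 1,6-vinylogous version on an alkoxymethylidene butenolide and its use for a medium ring are new. One ring is closed, the nine-membered ring O1–C1–C10–C9–C8–C7–C6–C5–C4, in a 9-exo-trig mode with respect to the C5=O+ bond of the oxocarbenium ion (9-endo-trig if counted on C5=C6 of 16). C4 is the only lasting new stereocentre and is controlled by C8: the tether has to leave ring B with C8–H turned towards the furanone C2–H and the OTES group outwards, the (4R) adduct would drive OTES into ring A when C5 flattens, and since the C4–C5 addition should be reversible (both partners are stabilised furans) while the loss of the methoxy group is not, the material should drain through the (4S) series, helped by the bulky C3–OTIPS group that keeps ring A exo over ring B; the C5 centre of 17 is lost again and the 5E geometry (C4 cis to C7) is the only one the nine-membered ring can hold. The step needs attack by C4 rather than C2, secured by the enol ether polarisation of C3=C4 next to O1 and by the poorer eight-membered alternative, and ring closure rather than oligomerisation, secured by slow addition at high dilution and by the two flat rings, which leave only three rotatable tether atoms.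

**Step 9**
Reactants: 18 (4S,5E,8S,10S)-11-bromo-3-oxo-8-(triethylsilyloxy)-13-nor-1,4-epoxygermacra-1,5,7(11)-trien-12,6-olide
Product: 19 (4S,5E,8S,10S)-11-bromo-8-hydroxy-3-oxo-13-nor-1,4-epoxygermacra-1,5,7(11)-trien-12,6-olide
Conditions: HF·pyridine, pyridine/THF, 0 °C
Reagents that add atoms: none
Why: Fluoride-induced cleavage of a secondary TES ether under buffered, non-basic conditions, which spare the γ-acidic C10–H, the bromobutenolide and the alkylidene group.

**Step 10**
Reactants: 19 (4S,5E,8S,10S)-11-bromo-8-hydroxy-3-oxo-13-nor-1,4-epoxygermacra-1,5,7(11)-trien-12,6-olide; 20 2,3-dibromopropanoyl chloride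
Product: 22 (4S,5E,8S,10S)-11-bromo-8-(2-bromoacryloyloxy)-3-oxo-13-nor-1,4-epoxygermacra-1,5,7(11)-trien-12,6-olide, via dibromopropanoate 21 (not isolated)
Conditions: 20, Et3N (4 equiv), DMAP (10 mol %), CH2Cl2, −20 to 0 °C
Reagents that add atoms: none
Why: Acylation of the C8 alcohol with an acid chloride and in situ E1cB loss of HBr from 21, the standard entry to 2-bromoacrylates, which avoids the polymerisable free acid; the C8–O bond is not touched, so the configuration is kept.

**Step 11**
Reactants: 22 (4S,5E,8S,10S)-11-bromo-8-(2-bromoacryloyloxy)-3-oxo-13-nor-1,4-epoxygermacra-1,5,7(11)-trien-12,6-olide; 23 (tributylstannyl)methanol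
Product: 24 (4S,5E,8S,10S)-13-hydroxy-8-[2-(hydroxymethyl)acryloyloxy]-3-oxo-1,4-epoxygermacra-1,5,7(11)-trien-12,6-olide (CNP0261115.1)
Conditions: 23 (3 equiv), Pd2(dba)3 (5 mol %), AsPh3 (20 mol %), BHT, NMP, 60 °C
Reagents that add atoms: none
Why: Twofold Stille hydroxymethylation: both C–Br bonds are α-bromo enoate bonds that undergo oxidative addition alike, the stannane transfers its hydroxymethyl group under neutral conditions, and both primary alcohols appear unprotected in the last step without touching any stereocentre.

**Compound list**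

1 | (S)-4-methoxy-2-methyl-4-oxobutanoic acid (4-methyl hydrogen (S)-2-methylsuccinate) | COC(=O)C[C@H](C)C(=O)O | starting material
2 | methyl (S)-4-(imidazol-1-yl)-3-methyl-4-oxobutanoate (acyl imidazole) | COC(=O)C[C@H](C)C(=O)n1ccnc1 | intermediate
3 | methyl (S)-4-[methoxy(methyl)amino]-3-methyl-4-oxobutanoate | COC(=O)C[C@H](C)C(=O)N(C)OC | intermediate
4 | but-3-yn-2-ol (racemic) | CC(O)C#C | starting material
5 | dilithiated but-3-yn-2-ol (lithium 4-lithiobut-3-yn-2-olate) | [Li]C#CC(C)O[Li] | intermediate
6 | methyl (3S)-7-hydroxy-3-methyl-4-oxooct-5-ynoate (epimer pair at C7 of the chain) | COC(=O)C[C@H](C)C(=O)C#CC(C)O | intermediate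
7 | methyl (3S)-6-(diethylamino)-7-hydroxy-3-methyl-4-oxooct-5-enoate (enaminone) | COC(=O)C[C@H](C)C(=O)C=C(N(CC)CC)C(C)O | intermediate
8 | methyl (3S)-3-(5-methyl-4-oxo-4,5-dihydrofuran-2-yl)butanoate (epimer pair at the ring CHMe carbon) | COC(=O)C[C@H](C)C1=CC(=O)C(C)O1 | intermediate
9 | methyl (3S)-3-[5-methyl-4-(triisopropylsilyloxy)furan-2-yl]butanoate | COC(=O)C[C@H](C)c1cc(O[Si](C(C)C)(C(C)C)C(C)C)c(C)o1 | intermediate
10 | (3S)-3-[5-methyl-4-(triisopropylsilyloxy)furan-2-yl]butanal | O=CC[C@H](C)c1cc(O[Si](C(C)C)(C(C)C)C(C)C)c(C)o1 | intermediate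
11 | 3,4-dibromofuran-2(5H)-one | O=C1OCC(Br)=C1Br | starting material
12 | trimethyl orthoformate | COC(OC)OC | starting material
13 | tert-butyl[(3,4-dibromofuran-2-yl)oxy]dimethylsilane | CC(C)(C)[Si](C)(C)Oc1occ(Br)c1Br | intermediate
14 | 3,4-dibromo-5-(dimethoxymethyl)furan-2(5H)-one | COC(OC)C1OC(=O)C(Br)=C1Br | intermediate
15 | (5Z)-3,4-dibromo-5-(methoxymethylidene)furan-2(5H)-one | CO/C=C1\OC(=O)C(Br)=C1Br | intermediate
16 | (5Z)-3-bromo-5-(methoxymethylidene)-4-{(1S,3S)-3-[5-methyl-4-(triisopropylsilyloxy)furan-2-yl]-1-(triethylsilyloxy)butyl}furan-2(5H)-one | CC[Si](CC)(CC)O[C@@H](C[C@H](C)c1cc(O[Si](C(C)C)(C(C)C)C(C)C)c(C)o1)C2=C(Br)C(=O)O/C2=C\OC | intermediate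
17 | ring-closure adduct (4S,8S,10S): furanone C4 bonded to C5H(OMe), ring B a 3-bromo-2-(triisopropylsilyloxy)furan, C8 OTES | CC[Si](CC)(CC)O[C@H]1C[C@H](C)C2=CC(=O)[C@](C)(C(OC)c3oc(O[Si](C(C)C)(C(C)C)C(C)C)c(Br)c31)O2 | intermediate
18 | (4S,5E,8S,10S)-11-bromo-3-oxo-8-(triethylsilyloxy)-13-nor-1,4-epoxygermacra-1,5,7(11)-trien-12,6-olide | CC[Si](CC)(CC)O[C@H]1C[C@H](C)C2=CC(=O)[C@](C)(/C=C3/OC(=O)C(Br)=C31)O2 | intermediate
19 | (4S,5E,8S,10S)-11-bromo-8-hydroxy-3-oxo-13-nor-1,4-epoxygermacra-1,5,7(11)-trien-12,6-olide | O[C@H]1C[C@H](C)C2=CC(=O)[C@](C)(/C=C3/OC(=O)C(Br)=C31)O2 | intermediate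
20 | 2,3-dibromopropanoyl chloride | O=C(Cl)C(Br)CBr | starting material
21 | 8-O-(2,3-dibromopropanoyl) ester of 19 | BrCC(Br)C(=O)O[C@H]1C[C@H](C)C2=CC(=O)[C@](C)(/C=C3/OC(=O)C(Br)=C31)O2 | intermediate
22 | 8-O-(2-bromoacryloyl) ester of 19 | C=C(Br)C(=O)O[C@H]1C[C@H](C)C2=CC(=O)[C@](C)(/C=C3/OC(=O)C(Br)=C31)O2 | intermediate
23 | (tributylstannyl)methanol | CCCC[Sn](CCCC)(CCCC)CO | starting material
24 | (4S,5E,8S,10S)-13-hydroxy-8-[2-(hydroxymethyl)acryloyloxy]-3-oxo-1,4-epoxygermacra-1,5,7(11)-trien-12,6-olide (CNP0261115.1) | C=C(CO)C(=O)O[C@H]1C[C@H](C)C2=CC(=O)[C@](C)(/C=C3/OC(=O)C(CO)=C31)O2 | target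

**Count**

Total steps: 11. Longest linear sequence: 10 steps (steps 1–5 and 7–11, from 1 to 24).

**Steps most likely to fail**

**Step 8.** Intermolecular addition may outrun the medium-ring closure. Facial selectivity at C4 may also be poor if the C4–C5 addition turns out not to be reversible.

The fallback uses known reaction types, makes C4 before the ring and closes the same ring at C5–C6. It sets out from 10 and 11 and comes back at 18.
- Aldehyde 10 is coupled with unsubstituted 11 under the conditions of step 7 to give the butenolide silyl ether F1.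
- The 3-silyloxyfuran of F1 is added to orthoformate 12 (BF3·OEt2, CH2Cl2, −78 °C, intermolecular Mukaiyama reaction). This gives the furanone acetal F2 as a C4 epimer pair, from which the (4S) isomer is separated by chromatography.
- TBSOTf/iPr2NEt at high dilution turns the butenolide into its 2-silyloxyfuran and ionises the acetal. An intramolecular vinylogous Mukaiyama aldol reaction then closes the ring to the methoxy lactone F3.
- DBU-induced β-elimination of methanol gives 18.

**Step 7.** Facial selectivity at the aldehyde may be low with this hindered alkenyl bromide. Turnover may also stall because the crowded chromium alkoxide is silylated slowly.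

The fallback moves stereocontrol from the C–C coupling to a ketone reduction. It sets out from 10 and 15 and comes back at 16.
- A ligand-free stoichiometric Nozaki–Hiyama–Kishi coupling (CrCl2, cat. NiCl2, DMSO) gives the carbinol epimer pair F4.
- Dess–Martin oxidation gives the ketone F5.
- Corey–Bakshi–Shibata reduction with the (R)-methyl oxazaborolidine and catecholborane, in which the fully substituted butenolide carbon C7 acts as the large group, gives the (8S)-alcohol F6.
- TESCl/imidazole gives 16.

**Step 11.** The 2-bromoacrylate may polymerise or lose bromine reductively before the slow transfer of the hydroxymethyl group, and the second coupling may stay incomplete.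

The fallback brings the side-chain alcohol in ready-made and protected, so that only the butenolide bromide has to couple. It sets out from 19 and comes back at 24.
- Commercial ethyl 2-(hydroxymethyl)acrylate is silylated (TBSCl, imidazole) to the silyl ether ester F7 and saponified (LiOH) to the protected acid F8.
- Yamaguchi esterification of 19 with F8 gives the bromo ester F9.
- A single Stille hydroxymethylation with 23 gives the mono-silyl ether F10.
- HF·pyridine gives 24.

**Further compounds**

F1 | step 8 | 3-bromo-4-{(1S,3S)-3-[5-methyl-4-(triisopropylsilyloxy)furan-2-yl]-1-(triethylsilyloxy)butyl}furan-2(5H)-one | CC[Si](CC)(CC)O[C@@H](C[C@H](C)c1cc(O[Si](C(C)C)(C(C)C)C(C)C)c(C)o1)C2=C(Br)C(=O)OC2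
F2 | step 8 | 3-bromo-4-{(1S,3S)-3-[(5S)-5-(dimethoxymethyl)-5-methyl-4-oxo-4,5-dihydrofuran-2-yl]-1-(triethylsilyloxy)butyl}furan-2(5H)-one | CC[Si](CC)(CC)O[C@@H](C[C@H](C)C1=CC(=O)[C@](C)(C(OC)OC)O1)C2=C(Br)C(=O)OC2
F3 | step 8 | 5-methoxy-5,6-dihydro derivative of 18 (C5 and C6 undefined) | CC[Si](CC)(CC)O[C@H]1C[C@H](C)C2=CC(=O)[C@](C)(C(OC)C3OC(=O)C(Br)=C31)O2
F4 | step 7 | free C8 carbinol corresponding to 16, C8 epimer pair | OC(C[C@H](C)c1cc(O[Si](C(C)C)(C(C)C)C(C)C)c(C)o1)C2=C(Br)C(=O)O/C2=C\OC
F5 | step 7 | C8 ketone corresponding to 16 | O=C(C[C@H](C)c1cc(O[Si](C(C)C)(C(C)C)C(C)C)c(C)o1)C2=C(Br)C(=O)O/C2=C\OC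
F6 | step 7 | (8S)-carbinol corresponding to 16 | O[C@@H](C[C@H](C)c1cc(O[Si](C(C)C)(C(C)C)C(C)C)c(C)o1)C2=C(Br)C(=O)O/C2=C\OC
F7 | step 11 | ethyl 2-[(tert-butyldimethylsilyloxy)methyl]acrylate | CCOC(=O)C(=C)CO[Si](C)(C)C(C)(C)C
F8 | step 11 | 2-[(tert-butyldimethylsilyloxy)methyl]acrylic acid | OC(=O)C(=C)CO[Si](C)(C)C(C)(C)C
F9 | step 11 | 8-O-{2-[(tert-butyldimethylsilyloxy)methyl]acryloyl} ester of 19 | C=C(CO[Si](C)(C)C(C)(C)C)C(=O)O[C@H]1C[C@H](C)C2=CC(=O)[C@](C)(/C=C3/OC(=O)C(Br)=C31)O2
F10 | step 11 | side-chain O-TBS ether of 24 | C=C(CO[Si](C)(C)C(C)(C)C)C(=O)O[C@H]1C[C@H](C)C2=CC(=O)[C@](C)(/C=C3/OC(=O)C(CO)=C31)O2
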